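## Analysis of the target

The target is a spiro compound: a 2,3,4-trimethoxybenzo-fused seven-membered ring C shares one carbon (C1′) with ring B, a cross-conjugated 2,6-dimethoxycyclohexa-2,5-dienone. Ring C runs C1′ (spiro), C7′H2, C8′H(CH3), C8H(CH3), C7H(OH), arene C1, arene C2. The three contiguous stereocentres are 7R, 8S and 8′R. The C7 hydroxyl is trans to the C8 methyl, and the C8 methyl is trans to the C8′ methyl, so all three substituents can sit pseudo-equatorial. C1′ is quaternary but not stereogenic, because the two arms of ring B are identical. The sensitive groups are the dienone (acid-induced dienone–phenol rearrangement, conjugate addition, easy reduction), the benzylic alcohol para to a methoxy group (easy ionisation) and the electron-rich arene. Two things make the synthesis hard. The quaternary carbon carries an arene with two ortho substituents, and the three stereocentres sit in a flexible ring with no neighbouring carbonyl through which they could be corrected. The strategy rests on the C7 carbinol lying next to the C8 methine while C1′ is already quaternary. This is the pattern of an aldehyde (C7, on ring A) adding to C8 of a (Z)-2-methylbut-2-enyl group on C1′. Because ring B is symmetric, that open precursor is achiral, so a chiral Lewis acid can set the absolute configuration during ring closure.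

## Retrosynthetic reasoning

**16 to 15 (C8′–H).** The C8′ methyl is traced back to an exocyclic methylene. C8′ is the only stereocentre not made in the ring closure, and the methylene is exactly what a carbonyl-ene reaction leaves behind. The forward step must add hydrogen to the 1,1-disubstituted alkene without touching the dienone and must place the new methyl trans to the C8 methyl.

**15 to 14 (C7–C8).** Cutting C7–C8 opens ring C and removes two stereocentres at once, leaving the achiral dienone aldehyde 14. A cut at C1′ instead would require the quaternary carbon and the ring to be made in the same event. Forward, the ring A aldehyde must act as enophile toward the trisubstituted alkene, take its hydrogen from the C8′ methyl, and do so on one enantiotopic face.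

**14 to 13 (two masked carbonyls).** The aldehyde is carried as a dioxolane and the ring B carbonyl as a dimethyl ketal. All organometallic and basic steps are thus run on a compound that has neither an aldehyde nor a Michael acceptor. The forward hydrolysis must free both without closing ring C prematurely.

**13 to 12 (C8′=C8).** The trisubstituted alkene comes from a methyl ketone by ethylidenation. The olefination must favour the Z isomer, since the alkene geometry decides the C7/C8 relation later.

**12 to 11 (C8′=O).** The methyl ketone comes from a terminal alkene by Wacker oxidation. An allyl group is the unit that a sigmatropic shift can deliver to C1′.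

**11 to 8 (C1′–C7′).** The quaternary carbon is formed by a [3,3] shift of an allyl group from C3′ to C1′ within a 3-oxido-1,5-diene, followed by O-methylation of the enolate. Two more obvious routes were rejected:
- A para-Claisen/Cope relay from an O-allyl ether of an aromatic ring B looks shorter. However, a 2,4,6-trisubstituted cyclohexadienone cannot tautomerise, is less stable than its aryl allyl ether and reverts to it.
- Intermolecular attack of an allyl nucleophile on an oxidised ring B would be drawn to the methoxy-bearing ortho carbons. C1′ is also screened on both faces by the perpendicular, doubly ortho-substituted arene.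

In the chosen design C4′ is an sp3 ketal carbon, so aromatisation is impossible and the shift is intramolecular.

**8 to 7 (C3′–allyl).** The rearrangement substrate comes from 1,2-addition of an allyl–magnesium reagent to the carbonyl of dienone 7.

**7 to 2 and 4 (C1′–arene).** The arene is joined to ring B by carbonyl addition of the aryllithium from 2 to quinone monoketal 4. An allylic transposition of the vinylogous ester then moves the carbonyl to C3′ and leaves the arene on the β-carbon. This replaces a biaryl coupling followed by dearomatisation and fixes the oxygen pattern of ring B from the start.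

**2 to 1 and 4 to 3.** Acetal protection of the bromo aldehyde 1, and oxidative ketalisation of phenol 3.

## Alternatives that were turned down

**Alternative 1: ring B built last by a Robinson-type spiroannulation.**
- Disconnection: the C1′–C6′ and C2′=C3′ bonds of ring B are cut. This gives the α-branched ring C aldehyde A1 (C1′ carries H and CHO) and the methoxylated enone A2.
- Forward key step: the enolate or an enamine of A1 adds through C1′ to A2, and the methoxymethyl carbon then condenses with the formyl group to give spiro enone A3.
- For: ring C arrives with its three stereocentres in place, nothing stereochemical remains at the end, and the fragile dienone appears only in the last steps. On these two points it is stronger than the chosen route.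
- Against: the Michael step must create the quaternary C1′ next to a doubly ortho-substituted arene from a hindered aldehyde, with an acceptor that polymerises easily. The aldol closure onto a neopentyl aldehyde is slow. A further dehydrogenation is needed to reach the dienone. The annulation creates no stereocentre, so the C7/C8/C8′ triad of A1 must be solved separately beforehand.
- Comparison: the chosen strategy instead forms ring C and two stereocentres in one step from an achiral compound, with a shorter overall count.

**Alternative 2: both methyl groups by conjugate addition and enolate methylation.**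
- Disconnection: the two C–CH3 bonds at C8′ and C8 are cut, back to the aryl enone A4.
- Forward key step: a copper-catalysed, ligand-controlled 1,4-addition of a methylzinc nucleophile to C8′, then methylation of the zinc enolate at C8 anti to the new methyl, gives ketone A5.
- For: the trans relation of the two methyls comes from a well-understood anti alkylation, and the absolute configuration from a broadly validated catalyst class. On the C8/C8′ relation it is stronger than the radical hydrogenation used here.
- Against: A4 has three acceptor positions, because the dienone offers two more β-carbons, and the aryl-conjugated seven-membered enone is the least electrophilic of them. Zinc enolates alkylate sluggishly, so protonation and loss of the trans control threaten. The C7 ketone of A5 must still be reduced with the 7R sense beside the dienone carbonyl. A4 itself already needs the spiro carbon and ring C.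
- Comparison: the chosen strategy sets C7 and C8 together and leaves one reduction.

**Alternative 3: aryne insertion into a cyclopentanone keto ester.**
- Disconnection: the arene C1–C7 and arene C2–C1′ bonds are cut, back to aryne A7 and keto ester A6, which derives from a C2-symmetric trans-dimethylcyclopentanone.
- Forward key step: the enolate carbon of A6 adds to the aryne carbon remote from methoxy, the aryl anion closes on the ketone, and the cyclobutoxide fragments to the ring-expanded keto ester A8.
- For: it is very convergent, the methoxy group steers the aryne regiochemistry correctly, and both methyl stereocentres come from a symmetric ketone with no selectivity problem. On the methyl stereocentres it is the strongest of all four plans.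
- Against: A8 has neither ring B nor the C7 oxygen. Its hindered aryl ketone must receive two carbon substituents to become the spiro dienone. The C7 ester must be degraded to a hydroxyl of defined configuration. This gives the longest endgame.
- Comparison: the chosen strategy has the quaternary carbon and ring B finished before the ring closure and ends one step after it.

Key step: step 9

Assumption: the sense of induction of BINOL–titanium catalysts for this ring size and a trisubstituted ene unit is not secure; (R)-BINOL is written in step 9 and the antipodal ligand is used if a pilot run shows that it leads to the 7S,8R series.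

## Route

Step 1
Reactants: 1 2-bromo-3,4,5-trimethoxybenzaldehyde
Product: 2 2-(2-bromo-3,4,5-trimethoxyphenyl)-1,3-dioxolane
Conditions: HOCH2CH2OH, p-TsOH (cat.), toluene, reflux, azeotropic removal of water
Reagents that add atoms: ethylene glycol, OCCO
Why: Acid-catalysed acetalisation; the dioxolane protects the aldehyde against the organolithium, Grignard, KH and ylide steps and is more acid-stable than an acyclic acetal, which matters in step 3.

Step 2
Reactants: 3 3,4,5-trimethoxyphenol
Product: 4 3,4,4,5-tetramethoxycyclohexa-2,5-dien-1-one
Conditions: PhI(OAc)2, MeOH, 0 °C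
Reagents that add atoms: methanol, CO
Why: Oxidative dearomatisation of a para-alkoxyphenol by the trivalent iodine reagent; methanol adds at the para carbon that already bears methoxy, the standard entry to para-quinone monoketals.

Step 3
Reactants: 2 2-(2-bromo-3,4,5-trimethoxyphenyl)-1,3-dioxolane; 4 3,4,4,5-tetramethoxycyclohexa-2,5-dien-1-one
Product: 7 3-[2-(1,3-dioxolan-2-yl)-4,5,6-trimethoxyphenyl]-5,6,6-trimethoxycyclohexa-2,4-dien-1-one, via aryllithium 5 (not isolated), via tertiary dienol 6 (not isolated)
Conditions: n-BuLi, THF, −78 °C; then 4, −78 to −40 °C; then aq. oxalic acid, THF, 0 °C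
Reagents that add atoms: water, O
Why: Bromine–lithium exchange gives 5, which adds 1,2 to the only carbonyl of the doubly vinylogous ester 4; dilute acid then ionises the doubly allylic tertiary alcohol of 6, water adds at a methoxy-bearing terminus and methanol is lost (Stork–Danheiser transposition), leaving the arene on the β-carbon of dienone 7, while the α-keto ketal and the dioxolane hydrolyse more slowly.

Step 4
Reactants: 7 3-[2-(1,3-dioxolan-2-yl)-4,5,6-trimethoxyphenyl]-5,6,6-trimethoxycyclohexa-2,4-dien-1-one
Product: 8 1-allyl-3-[2-(1,3-dioxolan-2-yl)-4,5,6-trimethoxyphenyl]-5,6,6-trimethoxycyclohexa-2,4-dien-1-ol (racemic)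
Conditions: allylMgBr, THF, −78 °C; then H2O
Reagents that add atoms: allylmagnesium bromide, C=CC[Mg]Br
Why: Grignard 1,2-addition; allyl reagents react through a six-membered transition state and prefer the carbonyl carbon even of conjugated, hindered ketones; the carbinol stereocentre is racemic and is erased in step 5, and the neutral work-up avoids a second allylic transposition.

Step 5
Reactants: 8 1-allyl-3-[2-(1,3-dioxolan-2-yl)-4,5,6-trimethoxyphenyl]-5,6,6-trimethoxycyclohexa-2,4-dien-1-ol
Product: 11 2-[2-(1-allyl-3,4,4,5-tetramethoxycyclohexa-2,5-dien-1-yl)-3,4,5-trimethoxyphenyl]-1,3-dioxolane, via potassium alkoxide 9 (not isolated), via potassium enolate 10 (not isolated)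
Conditions: KH, 18-crown-6, THF, 0 °C to rt; then Me2SO4, 0 °C
Reagents that add atoms: dimethyl sulfate, COS(=O)(=O)OC
Why: Anionic oxy-Cope rearrangement: the 3-oxido-1,5-diene 9 undergoes the [3,3] shift near room temperature and moves the allyl group from C3′ to the arene-bearing C1′, forming the quaternary carbon intramolecularly; no aromatisation can compete because C4′ is an sp3 ketal carbon. The enolate 10 is then O-methylated by the hard electrophile (its carbon terminus is neopentyl), which restores the second enol ether and makes ring B symmetric again.

Step 6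
Reactants: 11 2-[2-(1-allyl-3,4,4,5-tetramethoxycyclohexa-2,5-dien-1-yl)-3,4,5-trimethoxyphenyl]-1,3-dioxolane
Product: 12 1-{1-[2-(1,3-dioxolan-2-yl)-4,5,6-trimethoxyphenyl]-3,4,4,5-tetramethoxycyclohexa-2,5-dien-1-yl}propan-2-one
Conditions: PdCl2 (10 mol %), Cu(OAc)2 (20 mol %), O2 (1 atm), DMA/H2O (7:1), rt
Reagents that add atoms: water, O
Why: Tsuji–Wacker oxidation of the terminal alkene to the methyl ketone (Markovnikov oxypalladation by water, divalent palladium regenerated by copper and O2); the acetate-buffered, chloride-poor medium should spare the ketal, and the hindered trisubstituted enol ethers should not compete for palladium.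

Step 7
Reactants: 12 1-{1-[2-(1,3-dioxolan-2-yl)-4,5,6-trimethoxyphenyl]-3,4,4,5-tetramethoxycyclohexa-2,5-dien-1-yl}propan-2-one
Product: 13 2-(3,4,5-trimethoxy-2-{3,4,4,5-tetramethoxy-1-[(2Z)-2-methylbut-2-en-1-yl]cyclohexa-2,5-dien-1-yl}phenyl)-1,3-dioxolane
Conditions: EtPPh3Br, KN(SiMe3)2, THF, −78 °C to rt; AgNO3-impregnated silica to remove the E isomer
Reagents that add atoms: ethyltriphenylphosphonium bromide, CC[P+](c1ccccc1)(c1ccccc1)c1ccccc1.[Br-]
Why: Wittig olefination with the non-stabilised ethylidene ylide under lithium-free conditions; the bulky C7′H2 branch takes the place of the aldehyde substituent in the early puckered transition state, so the ylide methyl should end cis to it (Z). With ring B still a ketal there is no second carbonyl and no Michael acceptor for the basic ylide.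

Step 8
Reactants: 13 2-(3,4,5-trimethoxy-2-{3,4,4,5-tetramethoxy-1-[(2Z)-2-methylbut-2-en-1-yl]cyclohexa-2,5-dien-1-yl}phenyl)-1,3-dioxolane
Product: 14 2-{3,5-dimethoxy-1-[(2Z)-2-methylbut-2-en-1-yl]-4-oxocyclohexa-2,5-dien-1-yl}-3,4,5-trimethoxybenzaldehyde
Conditions: AcOH/THF/H2O (3:1:1), 40 °C
Reagents that add atoms: water, O
Why: Acid hydrolysis of both acetals: the doubly allylic ring ketal ionises readily and gives the cross-conjugated dienone, whose α-methoxy enone units resist further hydrolysis, and the electron-rich aryl dioxolane follows; acetic acid is too weak to trigger a Prins-type closure of the freed aldehyde onto the alkene.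

Step 9
Reactants: 14 2-{3,5-dimethoxy-1-[(2Z)-2-methylbut-2-en-1-yl]-4-oxocyclohexa-2,5-dien-1-yl}-3,4,5-trimethoxybenzaldehyde
Product: 15 (8S,9R)-9-hydroxy-2,3,3′,4,5′-pentamethoxy-8-methyl-7-methylidene-6,7,8,9-tetrahydrospiro[benzo[7]annulene-5,1′-cyclohexa[2,5]dien]-4′-one (lignan locants 7R,8S)
Conditions: TiCl2(OiPr)2 (20 mol %), (R)-BINOL (20 mol %), 4 Å MS, CH2Cl2, −20 to 0 °C
Reagents that add atoms: none
Why: The BINOL–titanium Lewis acid binds the aldehyde oxygen, and the aldehyde adds to the alkene in a concerted, asynchronous ene process: C7 bonds to C8 while the oxygen takes a hydrogen from the C8′ methyl through a six-membered array, leaving C8′=CH2. The closest known reaction type is the Lewis-acid-catalysed (2,4) carbonyl-ene cyclisation of unsaturated aldehydes to 3-methylenecycloalkanols, including seven-membered closures and BINOL–titanium enantioselective versions; the trisubstituted ene unit and the aryl aldehyde are the new features. Ring C closes in the 7-(2,4) mode: the tether joins C8′, the central carbon of the ene unit, to the aldehyde carbon through C7′, C1′ and the arene, the carbonyl is exo to the new ring and the alkene ends exocyclic. The C8 configuration relative to C7 is controlled by the Z alkene: the oxygen must sit over the C8′ methyl, the arene must point back along the tether, and the C8 methyl, which lies on the tether side of the alkene, therefore ends trans to the C7 oxygen. The absolute configuration (7R,8S) is controlled by the BINOL ligand, which selects one enantiotopic aldehyde face of the achiral precursor; both centres arise in the same bond-forming event, so one selection fixes both. The step needs chemoselectivity for the aldehyde over the dienone carbonyl (the aldehyde is less hindered and is the only carbonyl held over an alkene), regioselectivity in the hydrogen transfer (only the methyl is within reach in the closed array, and ring B has no allylic hydrogen) and a slow uncatalysed background (the aldehyde is non-enolisable and electron-rich). The quaternary C1′ and the rigid arene hold the partners together, which should offset the modest electrophilicity of the aldehyde, and the mild titanium catalyst avoids dienone–phenol rearrangement.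

Step 10
Reactants: 15 (8S,9R)-9-hydroxy-2,3,3′,4,5′-pentamethoxy-8-methyl-7-methylidene-6,7,8,9-tetrahydrospiro[benzo[7]annulene-5,1′-cyclohexa[2,5]dien]-4′-one
Product: 16 (7R,8S,9R)-9-hydroxy-2,3,3′,4,5′-pentamethoxy-7,8-dimethyl-6,7,8,9-tetrahydrospiro[benzo[7]annulene-5,1′-cyclohexa[2,5]dien]-4′-one (lignan locants 7R,8S,8′R)
Conditions: Mn(dpm)3 (10 mol %), PhSiH3, t-BuOOH, i-PrOH, rt
Reagents that add atoms: none
Why: Hydrogen-atom-transfer hydrogenation: the manganese hydride gives a hydrogen atom to the unhindered CH2 terminus and the tertiary C8′ radical takes the second one; delivery along the axial direction should leave the new methyl pseudo-equatorial and trans to the C8 methyl (8′R), the arrangement with all three ring C substituents equatorial. The C8′ radical has no favourable cyclisation onto ring B (four-membered or 5-endo), and the hindered trisubstituted dienone alkenes should react more slowly than the 1,1-disubstituted alkene.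

## Compound list

1 | 2-bromo-3,4,5-trimethoxybenzaldehyde | COc1cc(C=O)c(Br)c(OC)c1OC | starting material
2 | 2-(2-bromo-3,4,5-trimethoxyphenyl)-1,3-dioxolane | COc1cc(C2OCCO2)c(Br)c(OC)c1OC | intermediate
3 | 3,4,5-trimethoxyphenol | COc1cc(O)cc(OC)c1OC | starting material
4 | 3,4,4,5-tetramethoxycyclohexa-2,5-dien-1-one | COC1=CC(=O)C=C(OC)C1(OC)OC | intermediate
5 | [2-(1,3-dioxolan-2-yl)-4,5,6-trimethoxyphenyl]lithium | [Li]c1c(OC)c(OC)c(OC)cc1C1OCCO1 | intermediate
6 | 1-[2-(1,3-dioxolan-2-yl)-4,5,6-trimethoxyphenyl]-3,4,4,5-tetramethoxycyclohexa-2,5-dien-1-ol | OC1(c2c(OC)c(OC)c(OC)cc2C2OCCO2)C=C(OC)C(OC)(OC)C(OC)=C1 | intermediate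
7 | 3-[2-(1,3-dioxolan-2-yl)-4,5,6-trimethoxyphenyl]-5,6,6-trimethoxycyclohexa-2,4-dien-1-one | O=C1C=C(c2c(OC)c(OC)c(OC)cc2C2OCCO2)C=C(OC)C1(OC)OC | intermediate
8 | 1-allyl-3-[2-(1,3-dioxolan-2-yl)-4,5,6-trimethoxyphenyl]-5,6,6-trimethoxycyclohexa-2,4-dien-1-ol (racemic) | C=CCC1(O)C=C(c2c(OC)c(OC)c(OC)cc2C2OCCO2)C=C(OC)C1(OC)OC | intermediate
9 | potassium alkoxide of 8 | C=CCC1([O-])C=C(c2c(OC)c(OC)c(OC)cc2C2OCCO2)C=C(OC)C1(OC)OC.[K+] | intermediate
10 | potassium 3-allyl-3-[2-(1,3-dioxolan-2-yl)-4,5,6-trimethoxyphenyl]-5,6,6-trimethoxycyclohexa-1,4-dien-1-olate | C=CCC1(c2c(OC)c(OC)c(OC)cc2C2OCCO2)C=C([O-])C(OC)(OC)C(OC)=C1.[K+] | intermediate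
11 | 2-[2-(1-allyl-3,4,4,5-tetramethoxycyclohexa-2,5-dien-1-yl)-3,4,5-trimethoxyphenyl]-1,3-dioxolane | C=CCC1(c2c(OC)c(OC)c(OC)cc2C2OCCO2)C=C(OC)C(OC)(OC)C(OC)=C1 | intermediate
12 | 1-{1-[2-(1,3-dioxolan-2-yl)-4,5,6-trimethoxyphenyl]-3,4,4,5-tetramethoxycyclohexa-2,5-dien-1-yl}propan-2-one | CC(=O)CC1(c2c(OC)c(OC)c(OC)cc2C2OCCO2)C=C(OC)C(OC)(OC)C(OC)=C1 | intermediate
13 | 2-(3,4,5-trimethoxy-2-{3,4,4,5-tetramethoxy-1-[(2Z)-2-methylbut-2-en-1-yl]cyclohexa-2,5-dien-1-yl}phenyl)-1,3-dioxolane | COC1=CC(C/C(C)=C\C)(C=C(OC)C1(OC)OC)c1c(OC)c(OC)c(OC)cc1C1OCCO1 | intermediate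
14 | 2-{3,5-dimethoxy-1-[(2Z)-2-methylbut-2-en-1-yl]-4-oxocyclohexa-2,5-dien-1-yl}-3,4,5-trimethoxybenzaldehyde | COC1=CC(C/C(C)=C\C)(C=C(OC)C1=O)c1c(OC)c(OC)c(OC)cc1C=O | intermediate
15 | (8S,9R)-9-hydroxy-2,3,3′,4,5′-pentamethoxy-8-methyl-7-methylidene-6,7,8,9-tetrahydrospiro[benzo[7]annulene-5,1′-cyclohexa[2,5]dien]-4′-one | COC1=CC2(C=C(OC)C1=O)CC(=C)[C@H](C)[C@@H](O)c1cc(OC)c(OC)c(OC)c12 | intermediate
16 | (7R,8S,9R)-9-hydroxy-2,3,3′,4,5′-pentamethoxy-7,8-dimethyl-6,7,8,9-tetrahydrospiro[benzo[7]annulene-5,1′-cyclohexa[2,5]dien]-4′-one | COC1=CC2(C=C(OC)C1=O)C[C@@H](C)[C@H](C)[C@@H](O)c1cc(OC)c(OC)c(OC)c12 | target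

## Step count and least certain steps

Total steps: 10. Longest linear sequence: 9 steps (1, 2, 7, 8, 11, 12, 13, 14, 15, 16).

**Step 9 (key step).**
- What may go wrong: turnover may be low because the para-methoxy-conjugated aldehyde is a weak enophile and the dienone carbonyl with its flanking methoxy groups can tie up titanium by chelation. A stepwise cationic course would erase the geometric control and allow chloride capture or proton loss toward C7′. Facial selection by the ligand may be poor.
- Fallback: starting from 14, the closure is run with stoichiometric Me2AlCl (CH2Cl2, −78 °C), an achiral promoter of (2,4) ene cyclisations. This gives 15 together with its enantiomer, (8R,9S)-9-hydroxy-8-methyl-7-methylidene spirodienone F1. The mixture is esterified with (S)-2-methoxy-2-phenylacetic acid (DCC, DMAP) to the diastereomeric esters, the ester of 15 F2 and the ester of the enantiomer F3. These are separated by chromatography or crystallisation, and methanolysis of F2 (K2CO3, MeOH) returns to the route at 15.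

**Step 5.**
- What may go wrong: the potassium alkoxide may fragment by retro-allylation instead of rearranging, because C1′ is screened by the twisted arene. The enolate may be methylated at carbon.
- Fallback: starting from 8, the tertiary alcohol is methylated under non-basic conditions (MeOTf, 2,6-di-tert-butyl-4-methylpyridine, CH2Cl2) to the methyl ether 1-allyl-1,5,6,6-tetramethoxy-3-aryl-cyclohexa-2,4-diene F4. This is heated in toluene (110 °C) so that a neutral Cope rearrangement of the 3-methoxy-1,5-diene delivers the allyl group to C1′ and forms the enol ether in the same event. The route is rejoined at 11.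

**Step 3.**
- What may go wrong: the ring ketal of 6 may hydrolyse before the allylic transposition, which leads to a para-quinol. The linearly conjugated dienone 7 may also dimerise by cycloaddition.
- Fallback: starting from 2, the aryllithium 5 is trapped with 2-isopropoxy-4,4,5,5-tetramethyl-1,3,2-dioxaborolane to give the aryl pinacol boronate F5. Suzuki coupling with 5-bromo-2,3-dimethoxyphenol (Pd(OAc)2, SPhos, K3PO4, toluene/H2O) gives the biaryl phenol 5-aryl-2,3-dimethoxyphenol F6. Oxidation with PhI(OAc)2 in methanol, which adds methanol at the methoxy-bearing ortho carbon, returns to the route at 7.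

**Step 7.**
- What may go wrong: Z selectivity in the olefination of a methyl ketone may be insufficient, and the basic ylide may enolise the ketone.
- Fallback: starting from 12, the kinetic enolate (LiN(iPr)2, THF, −78 °C) is methylated with MeI to the ethyl ketone F7. E-selective enolisation toward the ethyl group (lithium 2,2,6,6-tetramethylpiperidide, LiBr) and trapping with N-(5-chloro-2-pyridyl)triflimide give the (E)-enol triflate F8, in which the triflate is trans to the terminal methyl. Stereoretentive methylation (Pd(PPh3)4, trimethylboroxine, K2CO3, dioxane) returns to the route at 13.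

**Step 10.**
- What may go wrong: the hydrogen atom may be delivered to the other face of the C8′ radical, giving the cis-dimethyl epimer. The dienone may undergo conjugate reduction by the metal hydride.
- Fallback: starting from 15, the hydroxyl is silylated (TBSOTf, 2,6-lutidine) to the silyl ether F9, so that it cannot direct a cationic catalyst. The methylene is hydrogenated under catalyst control with [Ir(cod)(tBu-PHOX)][B(C6H3-3,5-(CF3)2)4] and H2, the ligand enantiomer being chosen to give the 8′R silyl ether F10. HF·pyridine returns to the route at 16.

## Further compounds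

F1 | step 9 | (8R,9S)-9-hydroxy-2,3,3′,4,5′-pentamethoxy-8-methyl-7-methylidene-6,7,8,9-tetrahydrospiro[benzo[7]annulene-5,1′-cyclohexa[2,5]dien]-4′-one (enantiomer of 15) | COC1=CC2(C=C(OC)C1=O)CC(=C)[C@@H](C)[C@H](O)c1cc(OC)c(OC)c(OC)c12
F2 | step 9 | (S)-2-methoxy-2-phenylacetate of 15 | COC1=CC2(C=C(OC)C1=O)CC(=C)[C@H](C)[C@@H](OC(=O)[C@@H](OC)c3ccccc3)c1cc(OC)c(OC)c(OC)c12
F3 | step 9 | (S)-2-methoxy-2-phenylacetate of F1 | COC1=CC2(C=C(OC)C1=O)CC(=C)[C@@H](C)[C@H](OC(=O)[C@@H](OC)c3ccccc3)c1cc(OC)c(OC)c(OC)c12
F4 | step 5 | 2-[2-(5-allyl-3,4,4,5-tetramethoxycyclohexa-1,3-dien-1-yl)-3,4,5-trimethoxyphenyl]-1,3-dioxolane (methyl ether of 8) | C=CCC1(OC)C=C(c2c(OC)c(OC)c(OC)cc2C2OCCO2)C=C(OC)C1(OC)OC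
F5 | step 3 | 2-[2-(1,3-dioxolan-2-yl)-4,5,6-trimethoxyphenyl]-4,4,5,5-tetramethyl-1,3,2-dioxaborolane | COc1cc(C2OCCO2)c(B2OC(C)(C)C(C)(C)O2)c(OC)c1OC
F6 | step 3 | 5-[2-(1,3-dioxolan-2-yl)-4,5,6-trimethoxyphenyl]-2,3-dimethoxyphenol | COc1cc(-c2c(OC)c(OC)c(OC)cc2C2OCCO2)cc(O)c1OC
F7 | step 7 | 1-{1-[2-(1,3-dioxolan-2-yl)-4,5,6-trimethoxyphenyl]-3,4,4,5-tetramethoxycyclohexa-2,5-dien-1-yl}butan-2-one | CCC(=O)CC1(c2c(OC)c(OC)c(OC)cc2C2OCCO2)C=C(OC)C(OC)(OC)C(OC)=C1
F8 | step 7 | (2E)-1-{1-[2-(1,3-dioxolan-2-yl)-4,5,6-trimethoxyphenyl]-3,4,4,5-tetramethoxycyclohexa-2,5-dien-1-yl}but-2-en-2-yl trifluoromethanesulfonate | COC1=CC(C/C(OS(=O)(=O)C(F)(F)F)=C\C)(C=C(OC)C1(OC)OC)c1c(OC)c(OC)c(OC)cc1C1OCCO1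
F9 | step 10 | tert-butyldimethylsilyl ether of 15 | COC1=CC2(C=C(OC)C1=O)CC(=C)[C@H](C)[C@@H](O[Si](C)(C)C(C)(C)C)c1cc(OC)c(OC)c(OC)c12
F10 | step 10 | tert-butyldimethylsilyl ether of 16 | COC1=CC2(C=C(OC)C1=O)C[C@@H](C)[C@H](C)[C@@H](O[Si](C)(C)C(C)(C)C)c1cc(OC)c(OC)c(OC)c12
A1 | alternative 1 | ring C aldehyde with C1′ bearing H and CHO, C7 hydroxyl as silyl ether (C1′ epimers) | O=CC1C[C@@H](C)[C@H](C)[C@@H](O[Si](C)(C)C(C)(C)C)c2cc(OC)c(OC)c(OC)c12
A2 | alternative 1 | 1,3-dimethoxybut-3-en-2-one | COCC(=O)C(=C)OC
A3 | alternative 1 | spiro 2,6-dimethoxycyclohex-2-enone (epimers at C1′ and C5′) | COC1=CC2(CC(OC)C1=O)C[C@@H](C)[C@H](C)[C@@H](O[Si](C)(C)C(C)(C)C)c1cc(OC)c(OC)c(OC)c12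
A4 | alternative 2 | ring C aryl enone without methyl groups (C7 ketone, C8=C8′) | COC1=CC2(C=C(OC)C1=O)CC=CC(=O)c1cc(OC)c(OC)c(OC)c12
A5 | alternative 2 | trans-8,8′-dimethyl C7 ketone | COC1=CC2(C=C(OC)C1=O)C[C@@H](C)[C@H](C)C(=O)c1cc(OC)c(OC)c(OC)c12
A6 | alternative 3 | methyl trans-2,3-dimethyl-5-oxocyclopentane-1-carboxylate | O=C1C[C@@H](C)[C@H](C)C1C(=O)OC
A7 | alternative 3 | 3,4,5-trimethoxybenzyne | COC1=CC#CC(OC)=C1OC
A8 | alternative 3 | benzo-fused seven-membered keto ester (C1′ ketone, C7 ester) | O=C1C[C@@H](C)[C@H](C)C(C(=O)OC)c2cc(OC)c(OC)c(OC)c12
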